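The route rests on opening the spiro centre C13: the oxolane bond O9–C13 and the dihydrofuran bond O–C16 are both traced back to the 1,1-disubstituted alkene C13=C16 of hydroxy acid 24. In the key step an iodonium ion on this alkene lets the tertiary C9 hydroxyl close the oxolane (C9, C11, C12, C13, O) at C13, and the C15 carboxylate then displaces iodide at C16, closing the second five-membered ring (C13–C16, O) as a spiro lactone and fixing C13. The precursor is an open 3-methylenepentanoic acid chain on C9 of a tricyclic lactone core, built from 2-allylcyclohexane-1,3-dione by catalytic desymmetrisation and substrate-controlled relay.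

Key step: step 19

Remark: atoms are numbered as in labdanes (C19 lactone carbonyl, C20 lactone OCH2, C17 epoxide CH2, C15/C16 the CH= and OCH2 of the dihydrofuran); β is the face of the C19–O–C20 bridge. Compounds 1, 3 and 19 are assumed to be purchasable.

Step 1
Reactants: 1 2-allylcyclohexane-1,3-dione
Product: 2 2-allyl-2-(hydroxymethyl)cyclohexane-1,3-dione
Conditions: 37% aq. CH2O, NaHCO3 (cat.), THF, rt
Reagents that add atoms: formaldehyde, C=O
Why: aldol addition (hydroxymethylation) of the acidic 2-position of the 1,3-dione to formaldehyde makes the quaternary carbon that becomes C10; the adduct cannot dehydrate and no stereocenter is formed yet.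

Step 2
Reactants: 2 2-allyl-2-(hydroxymethyl)cyclohexane-1,3-dione; 3 2-(diethoxyphosphoryl)propanoic acid
Product: 4 (1-allyl-2,6-dioxocyclohexyl)methyl 2-(diethoxyphosphoryl)propanoate
Conditions: DCC, DMAP (cat.), CH2Cl2, 0 °C to rt
Reagents that add atoms: none
Why: Steglich esterification of the primary alcohol installs the C19/C4/C18 unit as a phosphonate and removes the retro-aldol pathway; no stereocenter at the future C10.

Step 3
Reactants: 4 (1-allyl-2,6-dioxocyclohexyl)methyl 2-(diethoxyphosphoryl)propanoate
Product: 5 [(1S,2S)-1-allyl-2-hydroxy-6-oxocyclohexyl]methyl 2-(diethoxyphosphoryl)propanoate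
Conditions: (R)-2-methyl-CBS-oxazaborolidine (20 mol %), catecholborane, toluene–CH2Cl2, −78 to −40 °C
Reagents that add atoms: none
Why: desymmetrising Corey–Bakshi–Shibata mono-reduction of the prochiral 2,2-disubstituted 1,3-diketone; the catalyst fixes the carbinol (future C9) as S, and hydride should add anti to the larger acyloxymethyl arm, so the choice of carbonyl sets the quaternary C10. The diastereomer from the other carbonyl, which has the opposite C10 configuration, is removed by chromatography, and catecholborane leaves the allyl group alone.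

Step 4
Reactants: 5 hydroxy ketone
Product: 6 [(1S,2S)-1-allyl-6-oxo-2-(triethylsilyloxy)cyclohexyl]methyl 2-(diethoxyphosphoryl)propanoate
Conditions: Et3SiCl, imidazole, DMF, 0 °C
Reagents that add atoms: chlorotriethylsilane, CC[Si](Cl)(CC)CC
Why: silylation of the secondary alcohol blocks acyl migration and alkoxide side reactions in the base-mediated steps that follow.

Step 5
Reactants: 6 silyl ether phosphonate
Product: 7 8a-allyl-4-methyl-8-(triethylsilyloxy)-1,5,6,7,8,8a-hexahydro-3H-isochromen-3-one (OSiEt3 cis to the lactone CH2)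
Conditions: NaH, THF, 0 to 40 °C
Reagents that add atoms: none
Why: intramolecular Horner–Wadsworth–Emmons olefination of the remaining ketone (C5) closes the unsaturated δ-lactone (C4=C5, C19–O–C20), which ties C19 to C20 on one face; no new stereocenter.

Step 6
Reactants: 7 allyl pentenolide
Product: 8 8a-(3-hydroxypropyl)-4-methyl-8-(triethylsilyloxy)-1,5,6,7,8,8a-hexahydro-3H-isochromen-3-one
Conditions: 9-BBN, THF, 0 °C to rt; then H2O2, pH 7 buffer
Reagents that add atoms: hydrogen peroxide, OO
Why: anti-Markovnikov hydroboration–oxidation of the terminal alkene only; the tetrasubstituted, conjugated C4=C5 alkene is inert to 9-BBN.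

Step 7
Reactants: 8 primary alcohol
Product: 9 8a-(3-iodopropyl)-4-methyl-8-(triethylsilyloxy)-1,5,6,7,8,8a-hexahydro-3H-isochromen-3-one
Conditions: I2, PPh3, imidazole, CH2Cl2, 0 °C
Reagents that add atoms: iodine, II
Why: Appel-type iodination turns C3 into the electrophile for ring A.

Step 8
Reactants: 9 iodide
Product: 10 tricyclic 5-ene lactone (4α-methyl, 4β-CO–O–CH2-10β bridge, 9β-OSiEt3)
Conditions: LiN(iPr)2, THF–DMPU, −78 to 0 °C
Reagents that add atoms: none
Why: intramolecular deconjugative α-alkylation of the lactone dienolate (γ-deprotonation at C6, C-alkylation at the α-carbon C4, 6-exo-tet) closes ring A and moves the alkene to C5=C6. The C4 stereocenter (methyl α, C19 β) is dictated by the lactone bridge already fixed at C10, since C4 and C10 become bridgeheads of one bicyclo[3.3.1] unit.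

Step 9
Reactants: 10 tricyclic 5-ene lactone
Product: 11 cis-fused 6β-alcohol (5β-H, 9β-OSiEt3)
Conditions: BH3·THF, THF, 0 °C to rt; then H2O2, pH 7 buffer
Reagents that add atoms: hydrogen peroxide, OO
Why: hydroboration–oxidation puts boron on the less hindered C6; syn addition should come from the lactone-side face because the other face is screened by the axial hydrogens on C1 and C3. Whichever face is attacked, C5 is reset in step 10.

Step 10
Reactants: 11 cis-fused 6β-alcohol
Product: 13 trans-fused 6-keto lactone, via cis-fused 6-keto lactone 12 (not isolated)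
Conditions: Dess–Martin periodinane, NaHCO3, CH2Cl2, rt; then DBU, CH2Cl2, rt
Reagents that add atoms: none
Why: Dess–Martin oxidation, then base equilibration of the C5 hydrogen α to the new ketone; the trans-fused ketone (C6 equatorial on ring A) is expected to be the thermodynamic isomer, which sets C5 as 5α-H.

Step 11
Reactants: 13 trans-fused 6-keto lactone
Product: 14 6β-alcohol (5α-H, 9β-OSiEt3)
Conditions: NaBH4, CeCl3·7H2O, MeOH, −40 °C
Reagents that add atoms: none
Why: Luche reduction; hydride adds from the α face because the β face is blocked by the axial C20 methylene and the C19 carbonyl, giving the axial 6β-alcohol. The protic medium keeps the alkoxide from attacking the lactone.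

Step 12
Reactants: 14 6β-alcohol
Product: 15 6β-(tert-butyldimethylsilyloxy)-9β-(triethylsilyloxy) lactone
Conditions: tBuMe2SiOTf, 2,6-lutidine, CH2Cl2, 0 °C
Reagents that add atoms: tert-butyldimethylsilyl trifluoromethanesulfonate, CC(C)(C)[Si](C)(C)OS(=O)(=O)C(F)(F)F
Why: silyl triflate protects the hindered axial alcohol with a group that outlasts the triethylsilyl ether.

Step 13
Reactants: 15 bis-silyl ether
Product: 17 9-keto lactone (6β-OSitBuMe2), via 9β-hydroxy lactone 16 (not isolated)
Conditions: PPTS, MeOH, 0 °C; then Dess–Martin periodinane, NaHCO3, CH2Cl2, rt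
Reagents that add atoms: none
Why: acid methanolysis removes the more labile triethylsilyl ether selectively and Dess–Martin oxidation gives the C9 ketone; the temporary C9 carbinol centre, having served to fix C10, is erased.

Step 14
Reactants: 17 9-keto lactone
Product: 18 8-methylene-9-keto lactone (enone)
Conditions: (CH2O)n, N-methylanilinium trifluoroacetate, THF, reflux
Reagents that add atoms: formaldehyde, C=O
Why: Mannich-type α-methylenation (amine-salt-mediated condensation with formaldehyde and elimination); C8 is the only enolisable α-carbon of the C9 ketone, and this installs C17.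

Step 15
Reactants: 19 3-methylbut-3-en-1-ol
Product: 20 3-methylenepentane-1,5-diol
Conditions: n-BuLi (2.1 equiv), TMEDA, hexane–Et2O, 0 °C to rt; then (CH2O)n, −78 °C to rt
Reagents that add atoms: formaldehyde, C=O
Why: double deprotonation gives the alkoxide–allyl dianion, which adds to formaldehyde at the allylic carbon; no stereocenter.

Step 16
Reactants: 20 3-methylenepentane-1,5-diol
Product: 21 5-iodo-3-methylenepentan-1-ol
Conditions: I2 (1 equiv), PPh3, imidazole, CH2Cl2, 0 °C
Reagents that add atoms: iodine, II
Why: Appel-type mono-iodination of the symmetrical diol with one equivalent of reagent; unreacted diol is recycled.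

Step 17
Reactants: 18 8-methylene-9-keto lactone; 21 5-iodo-3-methylenepentan-1-ol
Product: 23 9α-hydroxy diol with the 5-hydroxy-3-methylenepentyl chain 9β, via dilithio reagent 22 (not isolated)
Conditions: 21, t-BuLi (3.1 equiv), Et2O, −78 °C; CeCl3, THF, −78 °C; then 18, −78 °C
Reagents that add atoms: none
Why: iodine–lithium exchange on the lithium alkoxide, transmetalation to cerium and 1,2-addition to the hindered enone; the organocerium suppresses enolisation and conjugate addition. The bulky reagent should add along the equatorial (β) trajectory, away from the axial hydrogens on C5 and C7, which sets C9 with the hydroxyl α-axial and C11 β.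

Step 18
Reactants: 23 diol
Product: 24 hydroxy acid (3-methylenepentanoic acid chain on C9)
Conditions: TEMPO (cat.), PhI(OAc)2, MeCN–H2O (pH 7 buffer), rt
Reagents that add atoms: water, O
Why: TEMPO-catalysed oxidation takes the primary alcohol through the aldehyde hydrate to the acid and leaves the tertiary allylic alcohol and both alkenes untouched.

Step 19
Reactants: 24 hydroxy acid
Product: 26 spiro lactone (9α,13-epoxy-15,16-olide, 6β-OSitBuMe2, 8(17)-ene), via iodo ether acid 25 (not isolated)
Conditions: N-iodosuccinimide, CH2Cl2, −20 to 0 °C; then solvent switch, Cs2CO3, DMF, 60 °C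
Reagents that add atoms: none
Why: N-iodosuccinimide converts the electron-rich 1,1-disubstituted alkene into an iodonium ion, which the tertiary C9 hydroxyl opens at the more substituted carbon C13 to give iodo ether 25; after the solvent switch the caesium carboxylate displaces iodide at C16 in an intramolecular SN2 reaction, which forms the O–C16 bond and the γ-lactone. The closest known reaction types are iodoetherification of γ,δ-unsaturated alcohols and lactonisation of γ-halo carboxylates. The oxolane closes 5-exo-trig and the lactone 5-exo-tet. C13 is set in the first event by the substrate: in the envelope transition state the quaternary C10 lies pseudo-equatorial, and the small iodonium-bearing CH2 terminus rather than the CH2CO2H arm should take the position syn to the pseudo-axial C8, which places C16 cis to C8 as required. The step needs Markovnikov attack by O9 in preference to 4-exo attack by the un-ionised carboxylic acid, secured by running the first stage without base, and it needs the C8=C17 alkene to stay out, which it should because no nucleophile can reach an iodonium ion there in a five- or six-membered mode. No β-hydrogen is available next to C16 (C13 is quaternary), so elimination cannot compete with the substitution.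

Step 20
Reactants: 26 spiro lactone
Product: 27 6β-hydroxy spiro lactone
Conditions: HF·pyridine, pyridine, THF, 0 °C to rt
Reagents that add atoms: none
Why: fluoride cleavage of the hindered silyl ether under non-basic conditions, so that no 6β-alkoxide sits next to the C19 lactone carbonyl.

Step 21
Reactants: 27 6β-hydroxy spiro lactone
Product: 28 8β,17-epoxide
Conditions: VO(acac)2 (5 mol %), t-BuOOH, CH2Cl2, 0 °C to rt
Reagents that add atoms: tert-butyl hydroperoxide, CC(C)(C)OO
Why: vanadium-catalysed hydroxyl-directed epoxidation; the axial 6β-hydroxyl, homoallylic and 1,3-related to C8, should deliver oxygen to the β face of the C8=C17 alkene, setting C8 with oxygen β and C17 α.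

Step 22
Reactants: 28 8β,17-epoxide
Product: 29 6β-acetate
Conditions: Ac2O, DMAP, Et3N, CH2Cl2, rt
Reagents that add atoms: acetic anhydride, CC(=O)OC(C)=O
Why: DMAP-catalysed acetylation of the hindered axial alcohol; no stereocenter changes.

Step 23
Reactants: 29 6β-acetate
Product: 30 lactol (15-hydroxy-15,16-epoxide, anomers)
Conditions: disiamylborane (from BH3·THF and 2-methylbut-2-ene), THF, 0 °C to rt; then H2O2, pH 7 buffer, 0 °C
Reagents that add atoms: none
Why: disiamylborane reduces the unhindered γ-lactone to the lactol and should not touch the acetate, the hindered bridged δ-lactone or the epoxide; no alkene is left to be hydroborated.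

Step 24
Reactants: 30 lactol
Product: 31 target CNP0173713.2
Conditions: MsCl, Et3N, CH2Cl2, −20 °C to rt
Reagents that add atoms: none
Why: mesylation of the lactol hydroxyl and loss of methanesulfonate through the oxocarbenium ion gives the cyclic enol ether (lactol dehydration); C13 is quaternary, so only the C14=C15 alkene can form, and the sensitive enol ether is made last.

Compound list
1 | 2-allylcyclohexane-1,3-dione | C=CCC1C(=O)CCCC1=O | starting material
2 | 2-allyl-2-(hydroxymethyl)cyclohexane-1,3-dione | C=CCC1(CO)C(=O)CCCC1=O | intermediate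
3 | 2-(diethoxyphosphoryl)propanoic acid | CCOP(=O)(OCC)C(C)C(=O)O | starting material
4 | (1-allyl-2,6-dioxocyclohexyl)methyl 2-(diethoxyphosphoryl)propanoate | C=CCC1(COC(=O)C(C)P(=O)(OCC)OCC)C(=O)CCCC1=O | intermediate
5 | [(1S,2S)-1-allyl-2-hydroxy-6-oxocyclohexyl]methyl 2-(diethoxyphosphoryl)propanoate | C=CC[C@@]1(COC(=O)C(C)P(=O)(OCC)OCC)C(=O)CCC[C@@H]1O | intermediate
6 | [(1S,2S)-1-allyl-6-oxo-2-(triethylsilyloxy)cyclohexyl]methyl 2-(diethoxyphosphoryl)propanoate | C=CC[C@@]1(COC(=O)C(C)P(=O)(OCC)OCC)C(=O)CCC[C@@H]1O[Si](CC)(CC)CC | intermediate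
7 | 8a-allyl-4-methyl-8-(triethylsilyloxy)-1,5,6,7,8,8a-hexahydro-3H-isochromen-3-one (OSiEt3 cis to lactone CH2) | C=CC[C@@]12COC(=O)C(C)=C1CCC[C@@H]2O[Si](CC)(CC)CC | intermediate
8 | 8a-(3-hydroxypropyl) analogue of 7 | OCCC[C@@]12COC(=O)C(C)=C1CCC[C@@H]2O[Si](CC)(CC)CC | intermediate
9 | 8a-(3-iodopropyl) analogue of 7 | ICCC[C@@]12COC(=O)C(C)=C1CCC[C@@H]2O[Si](CC)(CC)CC | intermediate
10 | tricyclic 5-ene lactone (4α-methyl, 19,20-lactone bridge on the β face, 9β-OSiEt3) | C1CC[C@H](O[Si](CC)(CC)CC)[C@]23CCC[C@](C)(C(=O)OC2)C=13 | intermediate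
11 | cis-fused 6β-alcohol (5β-H, 9β-OSiEt3) | O[C@@H]1CC[C@H](O[Si](CC)(CC)CC)[C@]23CCC[C@](C)(C(=O)OC2)[C@@H]13 | intermediate
12 | cis-fused 6-keto lactone (5β-H) | O=C1CC[C@H](O[Si](CC)(CC)CC)[C@]23CCC[C@](C)(C(=O)OC2)[C@@H]13 | intermediate
13 | trans-fused 6-keto lactone (5α-H, 9β-OSiEt3) | O=C1CC[C@H](O[Si](CC)(CC)CC)[C@]23CCC[C@](C)(C(=O)OC2)[C@H]13 | intermediate
14 | 6β-alcohol (5α-H, 9β-OSiEt3) | O[C@@H]1CC[C@H](O[Si](CC)(CC)CC)[C@]23CCC[C@](C)(C(=O)OC2)[C@H]13 | intermediate
15 | 6β-(tert-butyldimethylsilyloxy)-9β-(triethylsilyloxy) lactone | CC(C)(C)[Si](C)(C)O[C@@H]1CC[C@H](O[Si](CC)(CC)CC)[C@]23CCC[C@](C)(C(=O)OC2)[C@H]13 | intermediate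
16 | 9β-hydroxy lactone (6β-OSitBuMe2) | CC(C)(C)[Si](C)(C)O[C@@H]1CC[C@H](O)[C@]23CCC[C@](C)(C(=O)OC2)[C@H]13 | intermediate
17 | 9-keto lactone (6β-OSitBuMe2) | CC(C)(C)[Si](C)(C)O[C@@H]1CCC(=O)[C@]23CCC[C@](C)(C(=O)OC2)[C@H]13 | intermediate
18 | 8-methylene-9-keto lactone | CC(C)(C)[Si](C)(C)O[C@@H]1CC(=C)C(=O)[C@]23CCC[C@](C)(C(=O)OC2)[C@H]13 | intermediate
19 | 3-methylbut-3-en-1-ol | CC(=C)CCO | starting material
20 | 3-methylenepentane-1,5-diol | OCCC(=C)CCO | intermediate
21 | 5-iodo-3-methylenepentan-1-ol | ICCC(=C)CCO | intermediate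
22 | lithium 5-lithio-3-methylenepentan-1-olate | [Li]CCC(=C)CCO[Li] | intermediate
23 | 9α-hydroxy-9β-(5-hydroxy-3-methylenepentyl)-8-methylene lactone | CC(C)(C)[Si](C)(C)O[C@@H]1CC(=C)[C@](O)(CCC(=C)CCO)[C@]23CCC[C@](C)(C(=O)OC2)[C@H]13 | intermediate
24 | hydroxy acid (5-substituted 3-methylenepentanoic acid) | CC(C)(C)[Si](C)(C)O[C@@H]1CC(=C)[C@](O)(CCC(=C)CC(=O)O)[C@]23CCC[C@](C)(C(=O)OC2)[C@H]13 | intermediate
25 | iodo ether acid (9α,13-epoxide, 13-CH2I, 13-CH2CO2H) | CC(C)(C)[Si](C)(C)O[C@@H]1CC(=C)[C@]2(CC[C@](CI)(CC(=O)O)O2)[C@]23CCC[C@](C)(C(=O)OC2)[C@H]13 | intermediate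
26 | spiro lactone (9α,13-epoxy-15,16-olide, 6β-OSitBuMe2, 8(17)-ene) | CC(C)(C)[Si](C)(C)O[C@@H]1CC(=C)[C@]2(CC[C@]3(CC(=O)OC3)O2)[C@]23CCC[C@](C)(C(=O)OC2)[C@H]13 | intermediate
27 | 6β-hydroxy spiro lactone | O[C@@H]1CC(=C)[C@]2(CC[C@]3(CC(=O)OC3)O2)[C@]23CCC[C@](C)(C(=O)OC2)[C@H]13 | intermediate
28 | 6β-hydroxy-8β,17-epoxide | O[C@@H]1C[C@@]2(CO2)[C@]2(CC[C@]3(CC(=O)OC3)O2)[C@]23CCC[C@](C)(C(=O)OC2)[C@H]13 | intermediate
29 | 6β-acetoxy-8β,17-epoxy spiro lactone | CC(=O)O[C@@H]1C[C@@]2(CO2)[C@]2(CC[C@]3(CC(=O)OC3)O2)[C@]23CCC[C@](C)(C(=O)OC2)[C@H]13 | intermediate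
30 | lactol (15-hydroxy, anomers) | CC(=O)O[C@@H]1C[C@@]2(CO2)[C@]2(CC[C@]3(CC(O)OC3)O2)[C@]23CCC[C@](C)(C(=O)OC2)[C@H]13 | intermediate
31 | CNP0173713.2 | CC(=O)O[C@@H]1C[C@@]2(CO2)[C@]2(CC[C@]3(C=COC3)O2)[C@]23CCC[C@](C)(C(=O)OC2)[C@H]13 | target

Total step count: 24. Longest linear sequence: 22 steps (steps 1–14 and 17–24).

Steps most likely to fail

Step 19. The iodonium ion may be captured by the carboxyl group in the 4-exo mode, and the facial discrimination at C13 may be weak. Fallback: the two ring closures are separated and the carboxyl group is introduced only after the first one. Setting out from diol 23, iodoetherification (I2, NaHCO3, MeCN, 0 °C), in which only the C9 hydroxyl can close a five-membered ring, should give the iodo ether alcohol F1 together with its C13 epimer F2. The epimers are separated at this stage, and F2 is returned to 23 by reductive elimination with zinc dust in ethanol. F1 is oxidised with TEMPO and PhI(OAc)2 in aqueous acetonitrile to iodo acid 25, which is closed to 26 with Cs2CO3 in DMF; the route is rejoined at compound 25.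

Step 3. The reagent may discriminate poorly between the two enantiotopic carbonyl groups, because the allyl and acyloxymethyl arms on the quaternary carbon are of similar size, and over-reduction to the diol is possible. Fallback: resolution in place of desymmetrisation. Setting out from dione 4, reduction with NaBH4 and CeCl3·7H2O in methanol at −78 °C and chromatographic removal of the trans isomers gives the racemic cis-hydroxy ketone, that is 5 and its enantiomer F3. A lipase-catalysed acylation with vinyl acetate (Candida antarctica lipase B, tert-butyl methyl ether) should acylate one enantiomer, written here as conversion of F3 into the acetate F4, which is separated. Unreacted 5 re-enters the route at compound 5.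

Step 21. Oxygen may be delivered to the α face, or the epoxidation may be sluggish, because the directing hydroxyl is only homoallylic and lies across the ring. Fallback: halohydrin route, which sets the same configuration without a directing group. Setting out from 27, N-bromosuccinimide in aqueous THF at 0 °C should form the bromonium ion on the more open α face, and water opens it at the tertiary C8 from the β face to give the bromohydrin F5 (8β-OH, 17-Br). DBU in CH2Cl2 then closes the 8β,17-epoxide, and the route is rejoined at compound 28.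

Further compounds
F1 | step 19 | iodo ether alcohol (9α,13-epoxide, 13-CH2I, 13-CH2CH2OH, C13 as in 25) | CC(C)(C)[Si](C)(C)O[C@@H]1CC(=C)[C@]2(CC[C@](CI)(CCO)O2)[C@]23CCC[C@](C)(C(=O)OC2)[C@H]13
F2 | step 19 | C13 epimer of F1 | CC(C)(C)[Si](C)(C)O[C@@H]1CC(=C)[C@]2(CC[C@@](CI)(CCO)O2)[C@]23CCC[C@](C)(C(=O)OC2)[C@H]13
F3 | step 3 | [(1R,2R)-1-allyl-2-hydroxy-6-oxocyclohexyl]methyl 2-(diethoxyphosphoryl)propanoate (enantiomer of 5) | C=CC[C@]1(COC(=O)C(C)P(=O)(OCC)OCC)C(=O)CCC[C@H]1O
F4 | step 3 | acetate of F3 | C=CC[C@]1(COC(=O)C(C)P(=O)(OCC)OCC)C(=O)CCC[C@H]1OC(C)=O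
F5 | step 21 | bromohydrin (6β-OH, 8β-OH, 17-Br) of 27 | O[C@@H]1C[C@@](O)(CBr)[C@]2(CC[C@]3(CC(=O)OC3)O2)[C@]23CCC[C@](C)(C(=O)OC2)[C@H]13
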